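Ring A is cut across C2–C3 and C4–C5, so that C3 and C4 (with the gem-dimethyl group and the C3 oxygen) come from one two-carbon alkenyl reagent. Its partner is a bridged bicyclo[2.2.2]octenedione made by dearomatizing a phenol, in which C2 is a ketone and C5=C6 an alkene bridge. Addition of the alkenyllithium to C2 and anionic oxy-Cope shift of the alkoxide form both bonds in one operation and unfold the cage into the decalin. The step exploits the cis fusion of rings A and B (H on C5 and CH3 on C10 on the same face) and the vicinal C2/C3 oxygens next to quaternary C4.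

Key step: step 9

Remark (numbering): C1–C10 are the decalin carbons of 29 (ring A = C1–C5, C10; ring B = C5–C10), C11–C15 the side chain, and β is the face of the C10 methyl group; this numbering is used for all intermediates.
Remark (reading of the target): the SMILES describes a cis-fused decalin (5β-H, 10β-CH3) with 2α-OH, 3α-acyloxy, 9α-H (side chain β), C7=C8, 13S, and an (S)-2-hydroxy-2-methylbutanoyl group.
Remark (assumption): the (R,R)-amide in step 7 is assumed to remove the enantiotopic proton that leads to 12; should the opposite sense be found, the (S,S)-amide is used instead.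

Step 1
Reactants: 1 methyl hydrogen (R)-3-methylglutarate
Product: 2 1-tert-butyl 5-methyl (3S)-3-methylpentanedioate
Conditions: tert-butyl 2,2,2-trichloroacetimidate, BF3·OEt2 (cat.), CH2Cl2/cyclohexane, rt
Reagents that add atoms: tert-butyl 2,2,2-trichloroacetimidate, CC(C)(C)OC(=N)C(Cl)(Cl)Cl
Why: Acid-catalysed transfer of the tert-butyl group from the trichloroacetimidate to the free carboxylic acid (imidate esterification) should protect the future C15 carboxyl without touching the methyl ester or the C13 stereocentre, which comes from the commercial (R)-half-ester.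

Step 2
Reactants: 2 1-tert-butyl 5-methyl (3S)-3-methylpentanedioate
Product: 3 tert-butyl (3S)-5-hydroxy-3-methylpentanoate
Conditions: LiBH4, THF, 0 °C to rt
Reagents that add atoms: none
Why: LiBH4 should reduce the methyl ester but not the hindered tert-butyl ester (chemoselective hydride reduction), so that the former ester carbon becomes C11 and C13 is unchanged.

Step 3
Reactants: 3 tert-butyl (3S)-5-hydroxy-3-methylpentanoate
Product: 4 tert-butyl (3R)-5-iodo-3-methylpentanoate
Conditions: I2, PPh3, imidazole, CH2Cl2, 0 °C
Reagents that add atoms: iodine, II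
Why: The Appel-type iodination converts the primary alcohol into the iodide by SN2 attack of iodide on the alkoxyphosphonium ion at C11, two carbons away from the stereocentre (whose descriptor changes only by priority).

Step 4
Reactants: 5 2-methoxy-3-methylphenol; 6 tert-butyldimethyl(vinyloxy)silane
Product: 8 rac-7-(tert-butyldimethylsilyloxy)-3,3-dimethoxy-4-methylbicyclo[2.2.2]oct-5-en-2-one, via masked ortho-benzoquinone 7 (not isolated)
Conditions: PhI(OAc)2, MeOH, 0 °C; then 6 (excess), rt to 50 °C
Reagents that add atoms: methanol, CO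
Why: Oxidative dearomatization with PhI(OAc)2 in methanol gives the masked ortho-benzoquinone, which is trapped by the enol ether in an inverse-electron-demand Diels–Alder reaction with the oxygen-bearing carbon bonding next to the carbonyl-flanked bridgehead, and the racemic stereocentres formed here are erased at dione 10.

Step 5
Reactants: 8 rac-7-(tert-butyldimethylsilyloxy)-3,3-dimethoxy-4-methylbicyclo[2.2.2]oct-5-en-2-one
Product: 9 rac-7-(tert-butyldimethylsilyloxy)-4-methylbicyclo[2.2.2]oct-5-en-2-one
Conditions: SmI2, THF/MeOH, −78 °C to rt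
Reagents that add atoms: none
Why: SmI2 should cleave both C–O bonds alpha to the ketone by single-electron transfer (reductive dealkoxylation of an alpha,alpha-dialkoxy ketone), leaving the alkene and the silyl ether untouched.

Step 6
Reactants: 9 rac-7-(tert-butyldimethylsilyloxy)-4-methylbicyclo[2.2.2]oct-5-en-2-one
Product: 10 4-methylbicyclo[2.2.2]oct-7-ene-2,6-dione
Conditions: CrO3, H2SO4, acetone/H2O, 0 °C
Reagents that add atoms: none
Why: Chromic acid in aqueous acetone removes the silyl ether and oxidizes the liberated secondary alcohol (chromic acid oxidation), giving the achiral Cs-symmetric beta-diketone in which the two carbonyl bridges are enantiotopic.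

Step 7
Reactants: 10 4-methylbicyclo[2.2.2]oct-7-ene-2,6-dione; 4 tert-butyl (3R)-5-iodo-3-methylpentanoate
Product: 12 cage dione with the C9 side chain syn to the C5=C6 bridge (tert-butyl (3S)-3-methyl-5-[4-methyl-2,6-dioxobicyclo[2.2.2]oct-7-en-3-yl]pentanoate), via lithium enolate 11 (not isolated)
Conditions: (R,R)-bis(1-phenylethyl)amine, n-BuLi, LiCl, THF, −78 °C; then 4, DMPU, −78 to −30 °C
Reagents that add atoms: none
Why: The chiral lithium amide should remove one enantiotopic alpha-proton (desymmetrizing deprotonation of a prochiral ketone) and enolate 11 is alkylated by 4 in an SN2 reaction on the less hindered face toward the C5=C6 bridge, which sets C9 and thereby fixes C7 and C10 of the cage.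

Step 8
Reactants: 13 isobutyraldehyde
Product: 15 1-(methoxymethoxy)-2-methylprop-1-ene, via potassium enolate 14 (not isolated)
Conditions: KH, THF, 0 °C; then MeOCH2Cl, −78 °C to rt
Reagents that add atoms: chloromethyl methyl ether, COCCl
Why: O-Alkylation of the potassium enolate of the alpha-branched aldehyde with the hard chloromethyl ether (enol ether formation) gives the enol ether, which has no alkene geometry to control.

Step 9
Reactants: 12 cage dione with the C9 side chain; 15 1-(methoxymethoxy)-2-methylprop-1-ene
Product: 19 cis-fused decalin diketone (tert-butyl ester; ring A 3α-methoxymethoxy-2-oxo-4,4-dimethyl; ring B 6-en-8-one; 5β-H; 9α-H; 10β-CH3), via alkenyllithium 16 (not isolated), via lithium alkoxide 17 (not isolated), via lithium enolate 18 (not isolated)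
Conditions: 15, s-BuLi, TMEDA, THF, −78 °C; then 12, −78 °C to 0 °C; aq NH4Cl
Reagents that add atoms: none
Why: Vinyl C–H lithiation of 15 gives the acyl-anion-type alkenyllithium 16, which adds to the C2 carbonyl of 12 and forms the C2–C3 bond; the lithium alkoxide 17 is a 3-oxido-1,5-diene (C4=C3–C2(O−)–C7–C6=C5) held in a boat by the bicyclo[2.2.2]octene, so it should undergo an anionic oxy-Cope [3,3] shift that makes C4–C5, breaks C2–C7 and releases the cage strain (because the C8 carbonyl is beta to the alkoxide, the same product can also arise stepwise by retro-aldol cleavage and vinylogous Michael addition). The closest known reaction type is the tandem alkenyl-metal addition/anionic oxy-Cope rearrangement of 2-alkenylbicyclo[2.2.2]oct-5-en-2-ols to cis-decalins. Ring A is closed by the suprafacial [3,3] shift through the boat transition state, formally a 6-endo bond formation between the enol-ether carbon C4 and the alkene carbon C5. C5 is set by delivery of C4 on the face of ring B that carries C1, which fixes the cis ring fusion, and quaternary C4 needs no control; C3 is set on protonation of enolate 18 from the exo (β) face, which gives the equatorial 3α ether, and since it is epimerizable it can be equilibrated to this more stable epimer. The step needs addition at C2 and not at C8, which should be secured by the alpha-branch at C9 and the side chain that screens the open face of C8, and it needs the alkenyl group on the side of the C5=C6 bridge, which is the open face of the C2 carbonyl.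

Step 10
Reactants: 19 cis-fused decalin diketone
Product: 20 3α-hydroxy diketone (19 without the methoxymethyl group)
Conditions: Me2BBr, CH2Cl2, −78 °C; then THF/H2O
Reagents that add atoms: none
Why: Me2BBr cleaves the methoxymethyl acetal at low temperature (Lewis-acid acetal cleavage) and frees the C3 hydroxyl while the tert-butyl ester, the enone and the C3 configuration are kept.

Step 11
Reactants: 21 (S)-2-hydroxy-2-methylbutanoic acid
Product: 23 (S)-2-methyl-2-(triethylsilyloxy)butanoic acid, via bis-silylated ester 22 (not isolated)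
Conditions: Et3SiCl, imidazole, DMF, rt; then K2CO3 (cat.), MeOH/H2O, 0 °C
Reagents that add atoms: chlorotriethylsilane, CC[Si](Cl)(CC)CC
Why: Exhaustive silylation followed by selective solvolysis of the labile silyl ester (protection of a tertiary alcohol) gives the free acid with the tertiary hydroxyl masked and the quaternary stereocentre untouched.

Step 12
Reactants: 20 3α-hydroxy diketone; 23 (S)-2-methyl-2-(triethylsilyloxy)butanoic acid
Product: 25 C3 ester (3α-[(S)-2-methyl-2-(triethylsilyloxy)butanoyloxy] diketone), via mixed anhydride 24 (not isolated)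
Conditions: 2,4,6-trichlorobenzoyl chloride, Et3N, THF, rt; then 20, DMAP, toluene, 40 °C
Reagents that add atoms: none
Why: Yamaguchi esterification through mixed anhydride 24 acylates the hindered C3 hydroxyl with retention at C3 (the equatorial 3α epimer being also the one favoured under the basic conditions) while the C2 ketone stands in for the C2 hydroxyl, so that the two oxygens never have to be told apart as a diol.

Step 13
Reactants: 25 C3 ester
Product: 27 2α-hydroxy C7=C8 enol triflate, via dilithium alkoxide enolate 26 (not isolated)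
Conditions: LiBH(s-Bu)3, THF, −78 °C; then N-(5-chloro-2-pyridyl)bis(trifluoromethanesulfonimide), −78 °C; AcOH
Reagents that add atoms: N-(5-chloro-2-pyridyl)bis(trifluoromethanesulfonimide), FC(F)(F)S(=O)(=O)N(c1ccc(Cl)cn1)S(=O)(=O)C(F)(F)F
Why: LiBH(s-Bu)3 should deliver hydride 1,4 to the beta-unsubstituted enone (conjugate reduction; the C7=C8 enolate is trapped regiospecifically as the enol triflate) and reduce the C2 ketone by equatorial attack from the exo face, opposite the syn-axial C4 methyl and C9, which gives the axial 2α-alcohol cis to the C3 ester.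

Step 14
Reactants: 27 2α-hydroxy C7=C8 enol triflate
Product: 28 tert-butyl ester and triethylsilyl ether of the target
Conditions: Me4Sn, Pd(PPh3)4 (cat.), LiCl, NMP, 60 °C
Reagents that add atoms: tetramethylstannane, C[Sn](C)(C)C
Why: Stille cross-coupling of the enol triflate with Me4Sn installs the C8 methyl group with the double bond fixed at C7=C8 under neutral conditions that should not move the C3 acyl group to the free C2 hydroxyl.

Step 15
Reactants: 28 tert-butyl ester and triethylsilyl ether of the target
Product: 29 (13S)-2α-hydroxy-3α-[(S)-2-hydroxy-2-methylbutanoyloxy]-5β,9α-H-labd-7-en-15-oic acid (the target)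
Conditions: CF3CO2H, CH2Cl2, H2O (trace), 0 °C to rt
Reagents that add atoms: none
Why: Acidolysis with CF3CO2H removes the tert-butyl ester as isobutene and the tertiary triethylsilyl ether in one operation (acid-labile protecting-group cleavage) without base, so that the C3 ester stays in place and 29 results.

Compound list
1 | methyl hydrogen (R)-3-methylglutarate | COC(=O)C[C@H](C)CC(=O)O | starting material
2 | 1-tert-butyl 5-methyl (3S)-3-methylpentanedioate | COC(=O)C[C@H](C)CC(=O)OC(C)(C)C | intermediate
3 | tert-butyl (3S)-5-hydroxy-3-methylpentanoate | OCC[C@H](C)CC(=O)OC(C)(C)C | intermediate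
4 | tert-butyl (3R)-5-iodo-3-methylpentanoate | ICC[C@H](C)CC(=O)OC(C)(C)C | intermediate
5 | 2-methoxy-3-methylphenol | COc1c(C)cccc1O | starting material
6 | tert-butyldimethyl(vinyloxy)silane | C=CO[Si](C)(C)C(C)(C)C | starting material
7 | 6,6-dimethoxy-5-methylcyclohexa-2,4-dien-1-one (masked ortho-benzoquinone) | COC1(OC)C(C)=CC=CC1=O | intermediate (not isolated)
8 | rac-7-(tert-butyldimethylsilyloxy)-3,3-dimethoxy-4-methylbicyclo[2.2.2]oct-5-en-2-one, silyloxy group syn to C5=C6 (racemic, one enantiomer drawn) | COC1(OC)C(=O)[C@@H]2C=C[C@@]1(C)C[C@H]2O[Si](C)(C)C(C)(C)C | intermediate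
9 | rac-7-(tert-butyldimethylsilyloxy)-4-methylbicyclo[2.2.2]oct-5-en-2-one (racemic, one enantiomer drawn) | C1C(=O)[C@@H]2C=C[C@@]1(C)C[C@H]2O[Si](C)(C)C(C)(C)C | intermediate
10 | 4-methylbicyclo[2.2.2]oct-7-ene-2,6-dione (achiral) | CC12CC(=O)C(C=C1)C(=O)C2 | intermediate
11 | enantioenriched lithium mono-enolate of 10 (enolate on the bridge that becomes C8/C9) | C[C@]12CC(=O)[C@H](C=C1)C([O-])=C2.[Li+] | intermediate (not isolated)
12 | tert-butyl (3S)-3-methyl-5-[4-methyl-2,6-dioxobicyclo[2.2.2]oct-7-en-3-yl]pentanoate, side chain syn to the alkene bridge, cage configuration that of C9/C10 in 29 | C[C@]12CC(=O)[C@H](C=C1)C(=O)[C@@H]2CC[C@H](C)CC(=O)OC(C)(C)C | intermediate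
13 | isobutyraldehyde | CC(C)C=O | starting material
14 | potassium 2-methylprop-1-en-1-olate | CC(C)=C[O-].[K+] | intermediate (not isolated)
15 | 1-(methoxymethoxy)-2-methylprop-1-ene | COCOC=C(C)C | intermediate
16 | [1-(methoxymethoxy)-2-methylprop-1-en-1-yl]lithium | [Li]C(OCOC)=C(C)C | intermediate (not isolated)
17 | lithium tertiary alkoxide from addition of 16 to the C2 carbonyl of 12, alkenyl group syn to the C5=C6 bridge | C[C@]12C[C@]([O-])(C(OCOC)=C(C)C)[C@H](C=C1)C(=O)[C@@H]2CC[C@H](C)CC(=O)OC(C)(C)C.[Li+] | intermediate (not isolated)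
18 | lithium C2=C3 enolate of 19 | COCOC1=C([O-])C[C@@]2(C)[C@H](C=CC(=O)[C@@H]2CC[C@H](C)CC(=O)OC(C)(C)C)C1(C)C.[Li+] | intermediate (not isolated)
19 | tert-butyl (13S)-3α-(methoxymethoxy)-2,8-dioxo-17-nor-5β,9α-H-labd-6-en-15-oate (cis-fused, 10β-CH3) | COCO[C@@H]1C(=O)C[C@@]2(C)[C@H](C=CC(=O)[C@@H]2CC[C@H](C)CC(=O)OC(C)(C)C)C1(C)C | intermediate
20 | tert-butyl (13S)-3α-hydroxy-2,8-dioxo-17-nor-5β,9α-H-labd-6-en-15-oate | O[C@@H]1C(=O)C[C@@]2(C)[C@H](C=CC(=O)[C@@H]2CC[C@H](C)CC(=O)OC(C)(C)C)C1(C)C | intermediate
21 | (S)-2-hydroxy-2-methylbutanoic acid | CC[C@](C)(O)C(=O)O | starting material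
22 | triethylsilyl (S)-2-methyl-2-(triethylsilyloxy)butanoate | CC[C@](C)(O[Si](CC)(CC)CC)C(=O)O[Si](CC)(CC)CC | intermediate (not isolated)
23 | (S)-2-methyl-2-(triethylsilyloxy)butanoic acid | CC[C@](C)(O[Si](CC)(CC)CC)C(=O)O | intermediate
24 | mixed anhydride of 23 with 2,4,6-trichlorobenzoic acid | CC[C@](C)(O[Si](CC)(CC)CC)C(=O)OC(=O)c1c(Cl)cc(Cl)cc1Cl | intermediate (not isolated)
25 | tert-butyl (13S)-3α-[(S)-2-methyl-2-(triethylsilyloxy)butanoyloxy]-2,8-dioxo-17-nor-5β,9α-H-labd-6-en-15-oate | CC[C@](C)(O[Si](CC)(CC)CC)C(=O)O[C@@H]1C(=O)C[C@@]2(C)[C@H](C=CC(=O)[C@@H]2CC[C@H](C)CC(=O)OC(C)(C)C)C1(C)C | intermediate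
26 | dilithium 2α-alkoxide C7=C8 enolate from 25 | CC[C@](C)(O[Si](CC)(CC)CC)C(=O)O[C@@H]1[C@H]([O-])C[C@@]2(C)[C@H](CC=C([O-])[C@@H]2CC[C@H](C)CC(=O)OC(C)(C)C)C1(C)C.[Li+].[Li+] | intermediate (not isolated)
27 | tert-butyl (13S)-2α-hydroxy-3α-[(S)-2-methyl-2-(triethylsilyloxy)butanoyloxy]-8-(trifluoromethylsulfonyloxy)-17-nor-5β,9α-H-labd-7-en-15-oate | CC[C@](C)(O[Si](CC)(CC)CC)C(=O)O[C@@H]1[C@H](O)C[C@@]2(C)[C@H](CC=C(OS(=O)(=O)C(F)(F)F)[C@@H]2CC[C@H](C)CC(=O)OC(C)(C)C)C1(C)C | intermediate
28 | tert-butyl (13S)-2α-hydroxy-3α-[(S)-2-methyl-2-(triethylsilyloxy)butanoyloxy]-5β,9α-H-labd-7-en-15-oate | CC[C@](C)(O[Si](CC)(CC)CC)C(=O)O[C@@H]1[C@H](O)C[C@@]2(C)[C@H](CC=C(C)[C@@H]2CC[C@H](C)CC(=O)OC(C)(C)C)C1(C)C | intermediate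
29 | (13S)-2α-hydroxy-3α-[(S)-2-hydroxy-2-methylbutanoyloxy]-5β,9α-H-labd-7-en-15-oic acid (2R,3S,5S,9S,10R) | CC[C@](C)(O)C(=O)O[C@@H]1[C@H](O)C[C@@]2(C)[C@H](CC=C(C)[C@@H]2CC[C@H](C)CC(=O)O)C1(C)C | target

Total step count: 15.
Longest linear sequence: 10 steps (steps 4, 5, 6, 7, 9, 10, 12, 13, 14, 15 from phenol 5; the branch from 1 through steps 1, 2, 3, 7 and onward is equally long).

Steps most likely to fail

Step 9. The alkenyllithium may add to the C8 carbonyl as well as to C2, or act as a base and enolize 12, and lithiation of 15 may occur at a methyl group. The fallback changes the order of events so that only one carbonyl is present. It sets out from dione 10, which is desymmetrized with the same chiral lithium amide in the presence of Me3SiCl to the mono(trimethylsilyl) enol ether F1. Alkenyllithium 16 then adds to the only carbonyl (C2), on the face away from the silyloxy group, and the alkoxide rearranges to the lithium enolate F2, which still carries the ring-B dienol silyl ether. MeLi then frees the C8 dienolate, which is alkylated at C9 with iodide 4 in the same flask (the epimerizable C9 settling with the side chain equatorial). The fallback comes back to the route at 19.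

Step 7. Discrimination between the enantiotopic protons may be incomplete, and C-alkylation of the hindered enolate with an unactivated iodide may be slow. The fallback sets the absolute configuration with an enzyme. It sets out from 10: a ketoreductase (NADPH recycled by glucose dehydrogenase, buffer at pH 7) reduces one enantiotopic carbonyl, the future C2, to the hydroxy ketone F3, a desymmetrizing monoreduction of the kind known for bicyclo[2.2.2]octane-2,6-diones with baker's yeast. The alkoxide enolate of F3 (two equivalents of LDA) is alkylated with 4 to the hydroxy ketone F4, and Dess–Martin oxidation of the carbinol comes back to the route at 12.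

Step 13. Hydride may be delivered 1,2 instead of 1,4 to the hindered enone, and the C3 acyl group may migrate to the C2 alkoxide before the quench. The fallback separates the two reductions. It sets out from 25: [(Ph3P)CuH]6 (cat.) with Et3SiH reduces only the enone to the triethylsilyl enol ether F5, and CsF with PhNTf2 converts it into the keto enol triflate F6. The C2 ketone is then reduced on its own with LiBH(s-Bu)3 at −78 °C with an acetic acid quench, which comes back to the route at 27.

Further compounds
F1 | step 9 | mono(trimethylsilyl) enol ether of dione 10 (enol ether on the bridge that becomes C8/C9) | C[C@]12CC(=O)[C@H](C=C1)C(O[Si](C)(C)C)=C2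
F2 | step 9 | lithium C2=C3 enolate of the cis-decalin carrying a ring-B 8-(trimethylsilyloxy)-6,8-diene | COCOC1=C([O-])C[C@@]2(C)[C@H](C=CC(O[Si](C)(C)C)=C2)C1(C)C.[Li+]
F3 | step 7 | 6-hydroxy-4-methylbicyclo[2.2.2]oct-7-en-2-one from monoreduction of 10 (hydroxyl on the future C2) | C[C@]12C[C@@H](O)[C@H](C=C1)C(=O)C2
F4 | step 7 | hydroxy ketone F3 alkylated at C9 with the side chain syn to the alkene bridge | C[C@]12C[C@@H](O)[C@H](C=C1)C(=O)[C@@H]2CC[C@H](C)CC(=O)OC(C)(C)C
F5 | step 13 | C7=C8 triethylsilyl enol ether of 25 with the C2 ketone intact | CC[C@](C)(O[Si](CC)(CC)CC)C(=O)O[C@@H]1C(=O)C[C@@]2(C)[C@H](CC=C(O[Si](CC)(CC)CC)[C@@H]2CC[C@H](C)CC(=O)OC(C)(C)C)C1(C)C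
F6 | step 13 | C7=C8 enol triflate with the C2 ketone intact | CC[C@](C)(O[Si](CC)(CC)CC)C(=O)O[C@@H]1C(=O)C[C@@]2(C)[C@H](CC=C(OS(=O)(=O)C(F)(F)F)[C@@H]2CC[C@H](C)CC(=O)OC(C)(C)C)C1(C)C
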